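**Retrosynthetic overview**
1. The rings are lettered A–B–C(Cl)–D in the order of the SMILES. All four benzene rings are bought (two 1,3,5-trimethoxybenzene, two phloroglucinol). No ring is formed; the work is three biaryl bonds, one C–Cl bond and the O-protecting groups.
2. The last operation is cleavage of the six methyl ethers on rings A and C.
3. The key disconnection is the central, tetra-ortho-oxygenated B–C bond. The native nucleophilic carbon of a free phloroglucinol ring (B) attacks ring C, which C–H plumbation has turned into an aryl-cation equivalent (aryllead triacetate).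
4. Both halves are the same biaryl, trimethoxyphenyl–phloroglucinol, made by the same polarity reversal. Used as it is, it is A–B (nucleophile). After O-acetylation (switches ring D off) and monochlorination (leaves one C–H on ring C), it is C–D.
5. Bond order: A–B and C–D in one reaction, then C–Cl, then B–C.

Assumption: the SMILES holds no stereocentre and no axial descriptor. Only the B–C axis could be stereogenic and it is left undefined, so the compound is made exactly as drawn and no axial configuration is claimed.

**Step 1**
Reactants: 1 1,3,5-trimethoxybenzene; 2 phloroglucinol (benzene-1,3,5-triol; anhydrous)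
Product: 4 2',4',6'-trimethoxybiphenyl-2,4,6-triol, via trimethoxyphenyllead triacetate 3 (not isolated)
Conditions: Pb(OAc)4 (1.0 equiv; 1 in 5% excess), CHCl3, 25 °C, dark, 3 h; then 2 (4 equiv), pyridine, 40 °C, 12 h, one flask; dilute H2SO4 wash
Reagents that add atoms: none
Why: Electrophilic C–H plumbation turns the normally nucleophilic ring carbon of 1 into an aryl-cation equivalent (3), which swaps an acetate for a phenoxide oxygen of 2 and delivers the aryl group to the ortho carbon by ligand coupling at tetravalent lead (Pinhey–Barton arylation), tautomerisation restoring the phenol, while the fourfold excess of cheap, water-removable 2 holds the reaction at monoarylation and no stereocentre is formed.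

**Step 2**
Reactants: 4 2',4',6'-trimethoxybiphenyl-2,4,6-triol
Product: 6 3'-chloro-2',4',6'-trimethoxybiphenyl-2,4,6-triyl triacetate, via biaryl triacetate 5 (not isolated)
Conditions: Ac2O (4 equiv), pyridine (5 equiv), DMAP (5 mol%), MeCN, 25 °C, 2 h; then NCS (1.0 equiv), 25→45 °C, 8 h, one flask
Reagents that add atoms: acetic anhydride CC(=O)OC(C)=O; N-chlorosuccinimide O=C1CCC(=O)N1Cl
Why: O-acetylation switches off the phloroglucinol ring, so the electrophilic aromatic chlorination goes only into the still activated trimethoxyphenyl ring at one of its two equivalent C–H positions, and the first chlorine deactivates that ring enough for one equivalent of NCS to stop at the monochloride.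

**Step 3 (key step)**
Reactants: 6 3'-chloro-2',4',6'-trimethoxybiphenyl-2,4,6-triyl triacetate; 4 2',4',6'-trimethoxybiphenyl-2,4,6-triol
Product: 9 hexa-O-methyl ether of the target (rings A and C methylated; rings B and D free), via chloroaryllead triacetate 7 (not isolated), via quaterphenyl triacetate 8 (not isolated)
Conditions: Pb(OAc)4 (1.0 equiv; 6 in 5% excess), AcOH (5 equiv), CHCl3, 45 °C, dark, 36 h; then 4 (2 equiv), pyridine, 60 °C, 24 h; then N2H4·H2O (20 equiv), MeOH, 25 °C, 1 h, argon, one flask; excess 4 recovered
Reagents that add atoms: none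
Why: Proposed new method: Pb(OAc)4 can attack 6 only at the single C–H of ring C (flanked by two OMe groups, ring D being switched off by its acetates), which gives the hexasubstituted aryl-cation equivalent 7 by electrophilic plumbation; 7 then takes up a phenoxide oxygen of 4 in place of acetate and forms the B–C bond at the ortho carbon by ligand coupling with loss of Pb(OAc)2 (Pinhey–Barton arylation), the twofold excess of 4 and the crowding around the last ring B C–H holding back a second arylation, and hydrazinolysis in the same flask removes the three acetates wherever they may have migrated; the closest known reaction types are the direct plumbation of 1,3-dimethoxy- and 1,3,5-trimethoxybenzene and the ortho-arylation of hindered phenols with 2,4,6-trimethoxyphenyllead triacetate, what is new is the crowding and the chlorine on the plumbated ring, and the new axis is formed without control because none is specified.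

**Step 4**
Reactants: 9 hexa-O-methyl ether of the target
Product: 10 target, 5-chloro-tetrafucol as in the given SMILES
Conditions: BBr3 (20 equiv), CH2Cl2, −78→25 °C, 24 h; MeOH quench, 0 °C, repeated evaporation with MeOH; argon; reversed-phase chromatography
Reagents that add atoms: none
Why: This is a BBr3 aryl methyl ether cleavage, in which boron coordinates each ether oxygen and bromide removes the methyl group as MeBr; the crowded, out-of-plane OMe groups of ring C are the most basic and cleave readily, the aryl chloride and the biaryl bonds are inert, no acyl group is left that could C-acylate the rings, and methanol carries boron away as B(OMe)3.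

**Compound list**
1 | 1,3,5-trimethoxybenzene | COc1cc(OC)cc(OC)c1 | starting material
2 | phloroglucinol (benzene-1,3,5-triol) | Oc1cc(O)cc(O)c1 | starting material
3 | (2,4,6-trimethoxyphenyl)lead triacetate | COc1cc(OC)c([Pb](OC(C)=O)(OC(C)=O)OC(C)=O)c(OC)c1 | intermediate
4 | 2',4',6'-trimethoxybiphenyl-2,4,6-triol | COc1cc(OC)c(-c2c(O)cc(O)cc2O)c(OC)c1 | intermediate
5 | 2',4',6'-trimethoxybiphenyl-2,4,6-triyl triacetate | COc1cc(OC)c(-c2c(OC(C)=O)cc(OC(C)=O)cc2OC(C)=O)c(OC)c1 | intermediate
6 | 3'-chloro-2',4',6'-trimethoxybiphenyl-2,4,6-triyl triacetate | COc1cc(OC)c(-c2c(OC(C)=O)cc(OC(C)=O)cc2OC(C)=O)c(OC)c1Cl | intermediate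
7 | [3-chloro-2,4,6-trimethoxy-5-(2,4,6-triacetoxyphenyl)phenyl]lead triacetate | COc1c(Cl)c(OC)c(-c2c(OC(C)=O)cc(OC(C)=O)cc2OC(C)=O)c(OC)c1[Pb](OC(C)=O)(OC(C)=O)OC(C)=O | intermediate
8 | quaterphenyl: ring A 2,4,6-trimethoxyphenyl; ring B 2,4,6-trihydroxy-1,3-phenylene; ring C 5-chloro-2,4,6-trimethoxy-1,3-phenylene; ring D 2,4,6-triacetoxyphenyl | COc1cc(OC)c(-c2c(O)cc(O)c(-c3c(OC)c(Cl)c(OC)c(-c4c(OC(C)=O)cc(OC(C)=O)cc4OC(C)=O)c3OC)c2O)c(OC)c1 | intermediate
9 | quaterphenyl as 8 with ring D 2,4,6-trihydroxyphenyl (hexa-O-methyl ether of the target) | COc1cc(OC)c(-c2c(O)cc(O)c(-c3c(OC)c(Cl)c(OC)c(-c4c(O)cc(O)cc4O)c3OC)c2O)c(OC)c1 | intermediate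
10 | chlorotetrafucol CNP0271703.0 | Oc1cc(O)c(-c2c(O)cc(O)c(-c3c(O)c(Cl)c(O)c(-c4c(O)cc(O)cc4O)c3O)c2O)c(O)c1 | target

**Totals**
Total step count: 4.
Longest linear sequence: 4 (1 → 4 → 6 → 9 → 10). Compound 4 enters twice, once as the precursor of the electrophile and once as the nucleophile.

**Steps most likely to fail, with fallbacks**

Step 3 is the riskiest. Ring C of 6 is crowded and deactivated by chlorine, so plumbation may be slow, and the hexasubstituted aryl group may couple poorly.
- The fallback moves the chlorine to the other inner ring. This gives the same target, because the deprotected chain reads the same from either end.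
- It sets out from 5 (step 2 stopped before NCS and 5 isolated) and from 4, and it comes back at 10.
- The trimethoxyphenyl ring of 5 is about as reactive as 1. It is plumbated with Pb(OAc)4 in CHCl3 at 25 °C to [2,4,6-trimethoxy-3-(2,4,6-triacetoxyphenyl)phenyl]lead triacetate F1.
- Separately, 4 is chlorinated on its free phloroglucinol ring (NCS 1.0 equiv, THF, −40→0 °C) to 3-chloro-2',4',6'-trimethoxybiphenyl-2,4,6-triol F2. This has only one C–H left on the nucleophilic ring, so a second arylation is impossible.
- F1 and F2 in CHCl3–pyridine at 60 °C give the ring-B-chlorinated quaterphenyl triacetate F3.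
- N2H4·H2O in MeOH gives the ring-B-chlorinated quaterphenyl hexaol F4.
- BBr3 as in step 4 gives 10.

Step 1 is next. Compound 2 may be arylated more than once, may be oxidised by tetravalent lead, or may stay out of solution.
- The fallback makes this bond by Suzuki–Miyaura cross-coupling instead. It sets out from 2 and comes back at 4.
- Compound 2 with MOMCl and NaH in DMF at 0 °C gives 1,3,5-tris(methoxymethoxy)benzene F5.
- NIS in MeCN at 25 °C gives 2-iodo-1,3,5-tris(methoxymethoxy)benzene F6.
- Coupling with purchased 2,4,6-trimethoxyphenylboronic acid (Pd(OAc)2 5 mol%, SPhos 10 mol%, K3PO4, toluene–water, 100 °C) gives 2,4,6-trimethoxy-2',4',6'-tris(methoxymethoxy)biphenyl F7.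
- HCl in MeOH at 40 °C releases 4.

Step 4 is third. The sixfold demethylation may stall at partly methylated phenols, and free 10 is polar, air-sensitive and hard to free from boron residues.
- The fallback does not isolate the phenol from the BBr3 reaction. It traps it as an ester, purifies that, and releases 10 under mild conditions.
- It sets out from 9 and comes back at 10.
- The crude residue after BBr3 and the MeOH quench is treated with Ac2O–pyridine at 25 °C to give the dodecaacetate of the target F8.
- F8 is stable and is chromatographed on silica. Partly methylated congeners separate here and can be returned to BBr3.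
- N2H4·H2O in degassed MeCN–MeOH at 25 °C, followed by acidic extraction, gives 10.

**Further compounds**
F1 | step 3 | [2,4,6-trimethoxy-3-(2,4,6-triacetoxyphenyl)phenyl]lead triacetate | COc1cc(OC)c(-c2c(OC(C)=O)cc(OC(C)=O)cc2OC(C)=O)c(OC)c1[Pb](OC(C)=O)(OC(C)=O)OC(C)=O
F2 | step 3 | 3-chloro-2',4',6'-trimethoxybiphenyl-2,4,6-triol | COc1cc(OC)c(-c2c(O)cc(O)c(Cl)c2O)c(OC)c1
F3 | step 3 | ring-B-chlorinated quaterphenyl triacetate | COc1cc(OC)c(-c2c(O)c(Cl)c(O)c(-c3c(OC)cc(OC)c(-c4c(OC(C)=O)cc(OC(C)=O)cc4OC(C)=O)c3OC)c2O)c(OC)c1
F4 | step 3 | ring-B-chlorinated quaterphenyl hexaol | COc1cc(OC)c(-c2c(O)c(Cl)c(O)c(-c3c(OC)cc(OC)c(-c4c(O)cc(O)cc4O)c3OC)c2O)c(OC)c1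
F5 | step 1 | 1,3,5-tris(methoxymethoxy)benzene | COCOc1cc(OCOC)cc(OCOC)c1
F6 | step 1 | 2-iodo-1,3,5-tris(methoxymethoxy)benzene | COCOc1cc(OCOC)c(I)c(OCOC)c1
F7 | step 1 | 2,4,6-trimethoxy-2',4',6'-tris(methoxymethoxy)biphenyl | COCOc1cc(OCOC)c(-c2c(OC)cc(OC)cc2OC)c(OCOC)c1
F8 | step 4 | dodecaacetate of the target | CC(=O)Oc1cc(OC(C)=O)c(-c2c(OC(C)=O)cc(OC(C)=O)c(-c3c(OC(C)=O)c(Cl)c(OC(C)=O)c(-c4c(OC(C)=O)cc(OC(C)=O)cc4OC(C)=O)c3OC(C)=O)c2OC(C)=O)c(OC(C)=O)c1
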